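Numbering used throughout: ring atoms C1(=O), C2(OMe), C3(H), C4(=O), C5(CH3), C6(chain); chain atoms C1'–C17' counted from the ring, with methyl branches on C9', C11', C13' and C15'.

## Analysis of the target

The target is a 1,4-benzoquinone with carbonyls at C1 and C4, a methoxy group on C2, hydrogen on C3, a methyl group on C5 and a saturated seventeen-carbon chain on C6. The chain is unbranched from C1' to C8' and then carries methyl groups on C9', C11', C13' and C15', each separated from the next by one methylene. Read along the chain, all four centres have the same sense, so the tetrad is all-syn; the descriptors 9'R,11'R,13'S,15'S change letter only because the CIP priorities switch in the middle of the array. The stereocentres lie eight methylenes from the ring and have no neighbouring functional group, so each must be set by an external chiral controller, and the minor diastereomers of such an oily hydrocarbon chain are very hard to remove. The methoxyquinone is an electrophile and a vinylogous ester that would not survive strong nucleophiles, hydride or strong base, so it is revealed last. The two difficulties are the handle-free all-syn tetrad and a ring whose four different substituents must be placed without regiochemical doubt. The plan rests on the ring pattern: oxygens on C2 and C4 meta to each other, a C-methyl on C5 and the chain on the neighbouring C6. Without the C1 oxygen this is a 5-alkyl-4-methylresorcinol, the arene that a tetraketide built on the branched C18 acyl unit gives when C5 closes onto the chain ketone C6.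

## Retrosynthetic reasoning

**33 to 32.** The O–CH3 bond on C2 is cut first. The methoxyquinone 33 is the most fragile form of the ring, and the hydroxyquinone 32 is a vinylogous acid whose oxygen can be alkylated under weak base. The forward step must alkylate that oxygen and not C3.

**32 to 31.** The C1 oxygen is removed, which takes the ring down to the arene 31. In 31 only C1 and C3 are unsubstituted, and only C1 is para to a hydroxyl (the C4 hydroxyl); the position para to the C2 hydroxyl is the methyl-bearing C5. A para-selective phenol oxidation therefore has one site to choose, and the surviving C2 hydroxyl ends up where the methoxy group is needed.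

**31 to 28.** The C5–C6 ring bond is cut, and an ester group is put back on C5. This opens the arene to the linear triketo ester 28, in which every ring carbon already has its final oxidation level and every substituent its final neighbour. Cutting here rather than joining the chain to a preformed arene avoids a 1,2,3,5-tetrasubstituted benzene with four positions to differentiate. The ester makes C5 a doubly activated carbon, which directs the aldol closure, and it must leave again for the ring to aromatize. The forward reaction has to close C5 onto C6 in preference to the other cyclization modes of a polyketone.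

**28 to 23 and 26.** The C6–C1 bond is cut. This separates the chiral chain, as the acyl donor 23, from an achiral four-carbon-plus-ester piece, the diketo ester 26, which reacts through its trianion 27 at the terminal carbon. The chain ketone carbon C6 is the carboxyl carbon of a C18 acid, so the chain fragment can be made at the stable acid oxidation level.

**26 to 24.** The C2–C3 bond is cut: 26 is the γ-acetylation product of the dianion 25 of commercial methyl 2-methylacetoacetate 24. The C5 methyl group and the ester are bought, not made.

**23 to 17 and 19.** Amide 23 comes from ester 22, and 22 from alkene 21 by saturation. The C6'=C7' bond of 21 is cut by a Wittig disconnection into aldehyde 17 and phosphonium salt 19 (ylide 20), which is made from bromo ester 18. The cut lies in the unbranched part of the chain, three atoms away from the nearest stereocentre, so it cannot disturb the tetrad, and the alkene geometry is irrelevant.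

**17 back to 5.** Aldehyde 17 comes from thioester 16. The four C–CH3 bonds on C9', C11', C13' and C15' are cut one at a time, each by conjugate addition of a methyl organometallic to an (E)-enethioate under a chiral copper catalyst (16 from 15, 13 from 12, 10 from 9, 7 from 6). Each enethioate is cut at its C=C bond into the next lower aldehyde (14, 11, 8) and the two-carbon ylide 4. The catalyst, not the growing chain, chooses the face, so the same ligand enantiomer in every cycle gives the all-syn array. The sequence ends at enethioate 6, made from acid 5; ylide 4 comes from acid 1 through 2 and 3.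

## Alternatives that were turned down

**Alternative 1: two-directional cuprate methylation.**
- Disconnection: the C9'–CH3 and C15'–CH3 bonds are cut together, back to bis-enoate A1, which already holds the C11' and C13' methyls.
- Forward key step: a dimethylcuprate with a chlorosilane additive adds to both enoate ends of A1; each resident methyl steers the incoming one syn by avoiding syn-pentane strain, giving diester A2.
- For: two stereocentres in one operation, no chiral reagent in the key step, and a tetrad with both ends functionalized.
- Against: the induction acts across a methylene from a δ-stereocentre and is dependable mainly with bulky esters, so the methyl-ester end of A1 is the weak one. An error at either end gives a diastereomer that cannot be removed. The absolute configuration of A1 rests only on which end of a meso-like core carries which ester, so a desymmetrization has to be added. After the key step one ester must be taken down to the C17' methyl and the other extended by seven carbons.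
- Comparison: it is stronger in stereocentres set per step. The chosen route offers per-centre catalyst control that does not depend on the chain, and it spends its one uncertain step on the ring, which A2 leaves unsolved.

**Alternative 2: assembly-line lithiation–borylation.**
- Disconnection: the seven C–C bonds from C8'–C9' to C14'–C15' are cut back to the primary boronic ester A3.
- Forward key step: seven homologations of A3 without isolation, four with the α-lithiated ethyl benzoate generated from stannane A5 and three with a chloromethyl carbenoid, giving secondary boronic ester A4. Each 1,2-migration is stereospecific, so the S configuration of A5 is copied four times.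
- For: reagent control at every centre, the C1'–C8' tether installed from the start, and the whole tetrad in one sequence.
- Against: four equivalents of enantiopure A5 and repeated cryogenic operations, with losses that multiply over seven unpurified stages. The boron on C15' of A4 must still be exchanged for the ethyl terminus, and the silyl ether brought to the acyl level of 23.
- Comparison: it is stronger than the chosen route in step count for the chain and in expected diastereomeric purity. The chosen route offers catalytic chirality with a cheap methyl source, intermediates that can be purified and checked after every cycle, and a ring construction from commodity pieces, which A4 does not address.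

**Alternative 3: Moore ring expansion.**
- Disconnection: the C4–C5 ring bond is cut, back to cyclobutenone A6, made by adding the alkenyllithium from vinyl iodide A7 to the methoxycyclobutenedione A8.
- Forward key step: heating A6 opens the four-membered ring to a dienylketene, and 6π electrocyclization followed by tautomerization gives hydroquinone A9, which mild oxidation would convert into 33.
- For: all four ring substituents are fixed by construction, the methoxy group arrives in place, and the late oxidation and methylation questions of the chosen route do not arise. On regiochemical security of the endgame it is the stronger plan.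
- Against: A7 must be made from an unsymmetrical ketone of the chain, where forming the iodoalkene toward the methyl side rather than the chain side is not controlled. A8 needs its own preparation, and the precious chain is committed as an organolithium.
- Comparison: from the stage of 23 it needs about six steps against four. The chosen route offers a ring made from an open-chain precursor with aqueous base, using no strained or organolithium intermediates derived from the chain, and it follows the presumed biogenesis.

Key step: step 18

Assumption: (S)-1-[(Rp)-2-(diphenylphosphino)ferrocenyl]ethyldicyclohexylphosphine is taken as the ligand enantiomer that delivers methyl to the enethioate face giving (3S)-7; if the sense of induction is the reverse, its mirror image is used in all four additions and nothing else changes.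

## Route

Step 1
Reactants: 1 bromoacetic acid
Product: 2 S-ethyl 2-bromoethanethioate
Conditions: EtSH, DCC, DMAP (cat.), CH2Cl2, 0 °C → rt
Reagents that add atoms: ethanethiol, CCS
Why: Carbodiimide (Steglich) thioesterification; the activated acyl group is far more electrophilic than the CH2Br carbon, so S-acylation should outrun S-alkylation at 0 °C.

Step 2
Reactants: 2 S-ethyl 2-bromoethanethioate
Product: 4 S-ethyl 2-(triphenyl-λ5-phosphanylidene)ethanethioate, via phosphonium bromide 3 (not isolated)
Conditions: PPh3, CH2Cl2, rt; then aq. Na2CO3 (two-phase), rt
Reagents that add atoms: triphenylphosphine, c1ccc(cc1)P(c1ccccc1)c1ccccc1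
Why: SN2 quaternization of the phosphine, then deprotonation of the acidic acyl-stabilized phosphonium salt by carbonate, the standard preparation of a stabilized Wittig reagent; carbonate is too weak to hydrolyse the thioester.

Step 3
Reactants: 5 (2E)-pent-2-enoic acid
Product: 6 S-ethyl (2E)-pent-2-enethioate
Conditions: EtSH (1.0 equiv), DCC, DMAP (cat.), CH2Cl2, 0 °C → rt
Reagents that add atoms: ethanethiol, CCS
Why: Steglich thioesterification; one equivalent of thiol, low temperature and only catalytic base should keep conjugate addition of the thiol to the new enethioate slow, and the E geometry is not touched.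

Step 4
Reactants: 6 S-ethyl (2E)-pent-2-enethioate
Product: 7 S-ethyl (3S)-3-methylpentanethioate
Conditions: MeMgBr, CuBr·SMe2 (cat.), (S)-1-[(Rp)-2-(diphenylphosphino)ferrocenyl]ethyldicyclohexylphosphine (cat.), t-BuOMe, –75 °C; MeOH, aq. NH4Cl
Reagents that add atoms: methylmagnesium bromide, C[Mg]Br
Why: Copper-catalysed asymmetric conjugate addition of a Grignard reagent to an α,β-unsaturated thioester; the thioester is electrophilic enough for 1,4-addition at low temperature without 1,2-addition. The chiral CuBr–diphosphine complex alone selects the alkene face and sets C15' (S).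

Step 5
Reactants: 7 S-ethyl (3S)-3-methylpentanethioate; 4 S-ethyl 2-(triphenyl-λ5-phosphanylidene)ethanethioate
Product: 9 S-ethyl (2E,5S)-5-methylhept-2-enethioate, via (3S)-3-methylpentanal 8 (not isolated)
Conditions: Et3SiH, Pd/C (cat.), CH2Cl2, rt; filtration; then 4, CH2Cl2, 40 °C
Reagents that add atoms: none
Why: Fukuyama reduction (palladium-catalysed hydrosilane reduction of a thioester) stops at the aldehyde; the volatile aldehyde stays in solution and is taken up by an E-selective Wittig olefination with the stabilized ylide. The stereocentre is β to the carbonyl and cannot epimerize.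

Step 6
Reactants: 9 S-ethyl (2E,5S)-5-methylhept-2-enethioate
Product: 10 S-ethyl (3S,5S)-3,5-dimethylheptanethioate
Conditions: MeMgBr, CuBr·SMe2 (cat.), (S)-1-[(Rp)-2-(diphenylphosphino)ferrocenyl]ethyldicyclohexylphosphine (cat.), t-BuOMe, –75 °C; MeOH, aq. NH4Cl
Reagents that add atoms: methylmagnesium bromide, C[Mg]Br
Why: Second catalytic asymmetric conjugate addition; the catalyst should override the weak bias of the remote δ-methyl, so the same ligand gives the same local sense of attack and sets C13' syn to C15'.

Step 7
Reactants: 10 S-ethyl (3S,5S)-3,5-dimethylheptanethioate; 4 S-ethyl 2-(triphenyl-λ5-phosphanylidene)ethanethioate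
Product: 12 S-ethyl (2E,5S,7S)-5,7-dimethylnon-2-enethioate, via (3S,5S)-3,5-dimethylheptanal 11 (not isolated)
Conditions: Et3SiH, Pd/C (cat.), CH2Cl2, rt; filtration; then 4, CH2Cl2, 40 °C
Reagents that add atoms: none
Why: Fukuyama reduction followed by Wittig olefination, as in step 5; neither operation touches the two stereocentres.

Step 8
Reactants: 12 S-ethyl (2E,5S,7S)-5,7-dimethylnon-2-enethioate
Product: 13 S-ethyl (3S,5S,7S)-3,5,7-trimethylnonanethioate
Conditions: MeMgBr, CuBr·SMe2 (cat.), (S)-1-[(Rp)-2-(diphenylphosphino)ferrocenyl]ethyldicyclohexylphosphine (cat.), t-BuOMe, –75 °C; MeOH, aq. NH4Cl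
Reagents that add atoms: methylmagnesium bromide, C[Mg]Br
Why: Third catalytic asymmetric conjugate addition under catalyst control; it sets C11' syn to C13'.

Step 9
Reactants: 13 S-ethyl (3S,5S,7S)-3,5,7-trimethylnonanethioate; 4 S-ethyl 2-(triphenyl-λ5-phosphanylidene)ethanethioate
Product: 15 S-ethyl (2E,5S,7S,9S)-5,7,9-trimethylundec-2-enethioate, via (3S,5S,7S)-3,5,7-trimethylnonanal 14 (not isolated)
Conditions: Et3SiH, Pd/C (cat.), CH2Cl2, rt; filtration; then 4, CH2Cl2, 40 °C
Reagents that add atoms: none
Why: Fukuyama reduction followed by Wittig olefination, as in step 5.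

Step 10
Reactants: 15 S-ethyl (2E,5S,7S,9S)-5,7,9-trimethylundec-2-enethioate
Product: 16 S-ethyl (3S,5S,7S,9S)-3,5,7,9-tetramethylundecanethioate
Conditions: MeMgBr, CuBr·SMe2 (cat.), (S)-1-[(Rp)-2-(diphenylphosphino)ferrocenyl]ethyldicyclohexylphosphine (cat.), t-BuOMe, –75 °C; MeOH, aq. NH4Cl
Reagents that add atoms: methylmagnesium bromide, C[Mg]Br
Why: Fourth catalytic asymmetric conjugate addition; it sets C9' syn to C11' and completes the all-syn tetrad, which here carries the descriptors S,S,S,S because the thioester carbon ranks highest.

Step 11
Reactants: 16 S-ethyl (3S,5S,7S,9S)-3,5,7,9-tetramethylundecanethioate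
Product: 17 (3S,5S,7S,9S)-3,5,7,9-tetramethylundecanal
Conditions: Et3SiH, Pd/C (cat.), CH2Cl2, rt
Reagents that add atoms: none
Why: Fukuyama reduction; this aldehyde is not volatile and can be isolated, and its nearest stereocentre is β to the carbonyl.

Step 12
Reactants: 18 methyl 7-bromoheptanoate
Product: 19 (7-methoxy-7-oxoheptyl)triphenylphosphonium bromide
Conditions: PPh3, MeCN, reflux
Reagents that add atoms: triphenylphosphine, c1ccc(cc1)P(c1ccccc1)c1ccccc1
Why: SN2 quaternization of the phosphine by a primary bromide; the ester is inert.

Step 13
Reactants: 19 (7-methoxy-7-oxoheptyl)triphenylphosphonium bromide; 17 (3S,5S,7S,9S)-3,5,7,9-tetramethylundecanal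
Product: 21 methyl (7Z,10S,12S,14S,16S)-10,12,14,16-tetramethyloctadec-7-enoate, via phosphonium ylide 20 (not isolated)
Conditions: NaN(SiMe3)2, THF, –78 °C → 0 °C; then 17, –78 °C → rt
Reagents that add atoms: none
Why: Wittig olefination with a non-stabilized ylide; the hindered amide base and low temperature should spare the methyl ester, and the Z/E ratio is irrelevant because the alkene is saturated next. The descriptors at C10 and C12 read S only because the alkene side gains CIP priority.

Step 14
Reactants: 21 methyl (7Z,10S,12S,14S,16S)-10,12,14,16-tetramethyloctadec-7-enoate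
Product: 22 methyl (10R,12R,14S,16S)-10,12,14,16-tetramethyloctadecanoate
Conditions: H2 (1 atm), Pd/C, EtOAc, rt
Reagents that add atoms: none
Why: Heterogeneous hydrogenation of an isolated disubstituted alkene; no other reducible group is present and no stereocentre is allylic to a position that could isomerize into it.

Step 15
Reactants: 22 methyl (10R,12R,14S,16S)-10,12,14,16-tetramethyloctadecanoate
Product: 23 (10R,12R,14S,16S)-N-methoxy-N,10,12,14,16-pentamethyloctadecanamide
Conditions: MeNHOMe·HCl, i-PrMgCl, THF, –20 °C → 0 °C
Reagents that add atoms: N,O-dimethylhydroxylamine hydrochloride, CNOC.Cl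
Why: Direct aminolysis of the ester by the magnesium amide formed in the flask (Weinreb amide synthesis); the chelated tetrahedral adduct should prevent a second addition.

Step 16
Reactants: 24 methyl 2-methyl-3-oxobutanoate
Product: 26 methyl 2-methyl-3,5-dioxohexanoate, via dilithium dianion 25 (not isolated)
Conditions: LiN(i-Pr)2 (2.1 equiv), THF, 0 °C; then MeC(O)N(OMe)Me, –78 °C → 0 °C; aq. HCl
Reagents that add atoms: N-methoxy-N-methylacetamide, CC(=O)N(C)OC
Why: γ-Acylation of a β-keto ester 1,3-dianion, which reacts at the last-formed terminal carbanion; the tetrahedral adduct of the N-methoxy amide holds until work-up, so the more acidic product cannot quench unreacted dianion.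

Step 17
Reactants: 26 methyl 2-methyl-3,5-dioxohexanoate (excess); 23 (10R,12R,14S,16S)-N-methoxy-N,10,12,14,16-pentamethyloctadecanamide
Product: 28 methyl (16R,18R,20S,22S)-2,16,18,20,22-pentamethyl-3,5,7-trioxotetracosanoate (epimers at C2 and enol tautomers), via trilithium trianion 27 (not isolated)
Conditions: LiN(i-Pr)2 (3.2 equiv per 26), THF, 0 °C; then 23, –78 °C → 0 °C; cold aq. HCl to pH 4
Reagents that add atoms: none
Why: Terminal acylation of the trianion of a 3,5-diketo ester, which reacts at its least stabilized carbanion; the amide forms a stable chelated adduct, so the triketo ester appears only on work-up. The cheap partner 26 is used in excess and 28 is carried on promptly.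

Step 18
Reactants: 28 methyl (16R,18R,20S,22S)-2,16,18,20,22-pentamethyl-3,5,7-trioxotetracosanoate
Product: 31 4-methyl-5-[(9R,11R,13S,15S)-9,11,13,15-tetramethylheptadecyl]benzene-1,3-diol, via aldol adduct 29 (not isolated), via enedione ester 30 (not isolated)
Conditions: KOH (1 M aq.), THF, argon, 0 °C → 50 °C; then aq. HCl to pH 2
Reagents that add atoms: none
Why: Proposed new method: excess hydroxide turns 28 into its polyanion, and the carbanion at C5, stabilized by the C4 ketone and the ester, adds to the C6 ketone, forming the C5–C6 bond and closing the one new ring, a six-membered carbocycle, in a 6-(enolendo)-exo-trig aldol closure to give 29. Elimination of the C6 hydroxyl toward C1, whose hydrogens lie between the C6 and C2 carbonyls, gives 30, which cannot aromatize because C5 is quaternary. Hydroxide then attacks the ester of 30, the one carbonyl not masked as an enolate, and the C5–CO2 bond breaks by saponification and decarboxylation of the vinylogous β-keto acid (or directly by retro-Claisen loss of the carbonate), releasing a dienolate that is the dianion of 31, so that aromatization drives the loss of the ester. The closest known reaction type is the aqueous-base aldol cyclization of 3,5,7-triketo esters to resorcylates, combined with the decarboxylative aromatization of quaternary β-keto esters; new is their union on a 2-methyl substrate. No stereocentre is formed, and the four chain stereocentres carry no acidic hydrogen and are eight methylenes away. The step needs closure from C5 onto C6 rather than Claisen closure of C1 onto the ester, lactonization of the C2 enol oxygen to a pyrone, or aldol attack of C1' on C4. C1 and C3 are more acidic than C5 but their aldol closures would give four-membered rings, C1' is activated by one carbonyl only, and water as the medium keeps the ester a poor acyl acceptor compared with chelating alkoxide media, which should leave C5-to-C6 closure as the main path. Acid is added only after ring closure is complete, so that a decarboxylation before cyclization cannot erase the regiocontrol.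

Step 19
Reactants: 31 4-methyl-5-[(9R,11R,13S,15S)-9,11,13,15-tetramethylheptadecyl]benzene-1,3-diol
Product: 32 2-hydroxy-5-methyl-6-[(9R,11R,13S,15S)-9,11,13,15-tetramethylheptadecyl]cyclohexa-2,5-diene-1,4-dione
Conditions: (KSO3)2NO (2.5 equiv), aq. KH2PO4, n-Bu4NHSO4 (cat.), CH2Cl2/H2O, rt
Reagents that add atoms: potassium nitrosodisulfonate, [K+].[K+].[O]N(S(=O)(=O)[O-])S(=O)(=O)[O-]
Why: Teuber oxidation: the nitroxyl radical takes the hydrogen of the C4 hydroxyl and a second equivalent couples with the phenoxyl radical at C1, the only unsubstituted carbon para to a hydroxyl (the position para to the C2 hydroxyl is the methyl-bearing C5). Loss of the imidodisulfonate gives the para-quinone and leaves the C2 hydroxyl as a vinylogous acid; the phase-transfer salt brings the lipophilic arene into contact with the aqueous oxidant.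

Step 20
Reactants: 32 2-hydroxy-5-methyl-6-[(9R,11R,13S,15S)-9,11,13,15-tetramethylheptadecyl]cyclohexa-2,5-diene-1,4-dione
Product: 33 2-methoxy-5-methyl-6-[(9R,11R,13S,15S)-9,11,13,15-tetramethylheptadecyl]cyclohexa-2,5-diene-1,4-dione (CNP0330767.1)
Conditions: (CH3O)2SO2, K2CO3, acetone, rt
Reagents that add atoms: dimethyl sulfate, COS(=O)(=O)OC
Why: O-Alkylation of the hydroxyquinone, a vinylogous carboxylic acid that carbonate deprotonates fully; the hard sulfate electrophile should react at oxygen, and the 2-methoxy-1,4-quinone is the more stable of the two possible O-methyl isomers. The chain stereocentres are not affected.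

## Compound list

1 | bromoacetic acid | OC(=O)CBr | starting material
2 | S-ethyl 2-bromoethanethioate | CCSC(=O)CBr | intermediate
3 | [2-(ethylsulfanyl)-2-oxoethyl]triphenylphosphonium bromide | CCSC(=O)C[P+](c1ccccc1)(c1ccccc1)c1ccccc1.[Br-] | intermediate
4 | S-ethyl 2-(triphenyl-λ5-phosphanylidene)ethanethioate | CCSC(=O)C=P(c1ccccc1)(c1ccccc1)c1ccccc1 | intermediate
5 | (2E)-pent-2-enoic acid | CC/C=C/C(=O)O | starting material
6 | S-ethyl (2E)-pent-2-enethioate | CC/C=C/C(=O)SCC | intermediate
7 | S-ethyl (3S)-3-methylpentanethioate | CC[C@H](C)CC(=O)SCC | intermediate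
8 | (3S)-3-methylpentanal | CC[C@H](C)CC=O | intermediate
9 | S-ethyl (2E,5S)-5-methylhept-2-enethioate | CC[C@H](C)C/C=C/C(=O)SCC | intermediate
10 | S-ethyl (3S,5S)-3,5-dimethylheptanethioate | CC[C@H](C)C[C@H](C)CC(=O)SCC | intermediate
11 | (3S,5S)-3,5-dimethylheptanal | CC[C@H](C)C[C@H](C)CC=O | intermediate
12 | S-ethyl (2E,5S,7S)-5,7-dimethylnon-2-enethioate | CC[C@H](C)C[C@H](C)C/C=C/C(=O)SCC | intermediate
13 | S-ethyl (3S,5S,7S)-3,5,7-trimethylnonanethioate | CC[C@H](C)C[C@H](C)C[C@H](C)CC(=O)SCC | intermediate
14 | (3S,5S,7S)-3,5,7-trimethylnonanal | CC[C@H](C)C[C@H](C)C[C@H](C)CC=O | intermediate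
15 | S-ethyl (2E,5S,7S,9S)-5,7,9-trimethylundec-2-enethioate | CC[C@H](C)C[C@H](C)C[C@H](C)C/C=C/C(=O)SCC | intermediate
16 | S-ethyl (3S,5S,7S,9S)-3,5,7,9-tetramethylundecanethioate | CC[C@H](C)C[C@H](C)C[C@H](C)C[C@H](C)CC(=O)SCC | intermediate
17 | (3S,5S,7S,9S)-3,5,7,9-tetramethylundecanal | CC[C@H](C)C[C@H](C)C[C@H](C)C[C@H](C)CC=O | intermediate
18 | methyl 7-bromoheptanoate | COC(=O)CCCCCCBr | starting material
19 | (7-methoxy-7-oxoheptyl)triphenylphosphonium bromide | COC(=O)CCCCCC[P+](c1ccccc1)(c1ccccc1)c1ccccc1.[Br-] | intermediate
20 | methyl 7-(triphenyl-λ5-phosphanylidene)heptanoate | COC(=O)CCCCCC=P(c1ccccc1)(c1ccccc1)c1ccccc1 | intermediate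
21 | methyl (7Z,10S,12S,14S,16S)-10,12,14,16-tetramethyloctadec-7-enoate | CC[C@H](C)C[C@H](C)C[C@H](C)C[C@H](C)C/C=C\CCCCCC(=O)OC | intermediate
22 | methyl (10R,12R,14S,16S)-10,12,14,16-tetramethyloctadecanoate | CC[C@H](C)C[C@H](C)C[C@H](C)C[C@H](C)CCCCCCCCC(=O)OC | intermediate
23 | (10R,12R,14S,16S)-N-methoxy-N,10,12,14,16-pentamethyloctadecanamide | CC[C@H](C)C[C@H](C)C[C@H](C)C[C@H](C)CCCCCCCCC(=O)N(C)OC | intermediate
24 | methyl 2-methyl-3-oxobutanoate (methyl 2-methylacetoacetate) | COC(=O)C(C)C(C)=O | starting material
25 | dilithium dianion of methyl 2-methyl-3-oxobutanoate | [Li+].[Li+].C=C([O-])C(C)=C([O-])OC | intermediate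
26 | methyl 2-methyl-3,5-dioxohexanoate | CC(=O)CC(=O)C(C)C(=O)OC | intermediate
27 | trilithium trianion of methyl 2-methyl-3,5-dioxohexanoate | [Li+].[Li+].[Li+].C=C([O-])C=C([O-])C(C)=C([O-])OC | intermediate
28 | methyl (16R,18R,20S,22S)-2,16,18,20,22-pentamethyl-3,5,7-trioxotetracosanoate | CC[C@H](C)C[C@H](C)C[C@H](C)C[C@H](C)CCCCCCCCC(=O)CC(=O)CC(=O)C(C)C(=O)OC | intermediate
29 | methyl 2-hydroxy-1-methyl-4,6-dioxo-2-[(9R,11R,13S,15S)-9,11,13,15-tetramethylheptadecyl]cyclohexane-1-carboxylate | CC[C@H](C)C[C@H](C)C[C@H](C)C[C@H](C)CCCCCCCCC1(O)CC(=O)CC(=O)C1(C)C(=O)OC | intermediate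
30 | methyl 1-methyl-4,6-dioxo-2-[(9R,11R,13S,15S)-9,11,13,15-tetramethylheptadecyl]cyclohex-2-ene-1-carboxylate | CC[C@H](C)C[C@H](C)C[C@H](C)C[C@H](C)CCCCCCCCC1=CC(=O)CC(=O)C1(C)C(=O)OC | intermediate
31 | 4-methyl-5-[(9R,11R,13S,15S)-9,11,13,15-tetramethylheptadecyl]benzene-1,3-diol | CC[C@H](C)C[C@H](C)C[C@H](C)C[C@H](C)CCCCCCCCc1cc(O)cc(O)c1C | intermediate
32 | 2-hydroxy-5-methyl-6-[(9R,11R,13S,15S)-9,11,13,15-tetramethylheptadecyl]cyclohexa-2,5-diene-1,4-dione | CC[C@H](C)C[C@H](C)C[C@H](C)C[C@H](C)CCCCCCCCC1=C(C)C(=O)C=C(O)C1=O | intermediate
33 | 2-methoxy-5-methyl-6-[(9R,11R,13S,15S)-9,11,13,15-tetramethylheptadecyl]cyclohexa-2,5-diene-1,4-dione (CNP0330767.1) | CC[C@H](C)C[C@H](C)C[C@H](C)C[C@H](C)CCCCCCCCC1=C(C)C(=O)C=C(OC)C1=O | target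

## Step count and least certain steps

Total step count: 20. Longest linear sequence: 16 steps (from 5 through steps 3–11, 13–15 and 17–20; the path from 1 through steps 1, 2 and 5 onward is equally long).

**Step 18 (key step, proposed new method).** The most likely failures are these:
- cyclization by another mode, because the tertiary C5 carbanion is slower than the methylene carbanion of the known substrates;
- stalling at the enedione ester stage, because the neopentyl-type ester next to an enolate hydrolyses slowly;
- saponification and decarboxylation before ring closure, which would remove the group that directs the aldol.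

Fallback with known chemistry, from 23 to 31: amide 23 would acylate, under the conditions of step 17, the trianion of methyl 3,5-dioxohexanoate F1 (made from methyl acetoacetate as 26 is made from 24), giving methyl (16R,18R,20S,22S)-16,18,20,22-tetramethyl-3,5,7-trioxotetracosanoate F2. In F2 the nucleophilic carbon is a methylene, so aqueous KOH brings about the established triketo-ester aldol cyclization in which the ester stays and the ring aromatizes by enolization, giving methyl 2,4-dihydroxy-6-[(9R,11R,13S,15S)-9,11,13,15-tetramethylheptadecyl]benzoate F3. The ester carbon then becomes the C5 methyl group: LiAlH4 in THF reduces F3 to 4-(hydroxymethyl)-5-[(9R,11R,13S,15S)-9,11,13,15-tetramethylheptadecyl]benzene-1,3-diol F4, and ionic hydrogenation of this ortho,para-dihydroxybenzyl alcohol (Et3SiH, CF3CO2H, CH2Cl2) gives 31. The C5–C6 aldol disconnection is kept; only the origin of the methyl group changes.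

**Step 17.** The trianion is a strong base, so proton transfer from the α-methylene of 23 can compete with acylation. The third deprotonation of 26, at the tertiary C2–H, may be incomplete. The product may also lactonize during acidic work-up.

Fallback, from 22 to 28: ester 22 would be reduced with i-Bu2AlH (CH2Cl2, –78 °C) to (10R,12R,14S,16S)-10,12,14,16-tetramethyloctadecanal F5. Aldol addition of trianion 27 to F5 at –78 °C, which is faster than enolization of an aldehyde, gives methyl (16R,18R,20S,22S)-7-hydroxy-2,16,18,20,22-pentamethyl-3,5-dioxotetracosanoate F6. Oxidation of the C7 carbinol with Dess–Martin periodinane (CH2Cl2, NaHCO3) gives 28.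

**Step 19.** Radical attack at C3, which is flanked by both hydroxyls, or further oxidation and coupling of the hydroxyquinone may compete. Mixing of the lipophilic substrate with the aqueous radical salt may be poor.

Fallback, from 31 to 32: Vilsmeier–Haack formylation (POCl3, DMF) at C1, the position para to the C4 hydroxyl, gives 2,4-dihydroxy-5-methyl-6-[(9R,11R,13S,15S)-9,11,13,15-tetramethylheptadecyl]benzaldehyde F7. Dakin oxidation (H2O2, aq. NaOH, argon) exchanges the formyl group for a hydroxyl to give 5-methyl-6-[(9R,11R,13S,15S)-9,11,13,15-tetramethylheptadecyl]benzene-1,2,4-triol F8, and mild oxidation of this hydroxyhydroquinone (FeCl3 or air) gives 32.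

**Step 20.** The anion of 32 is ambident: alkylation at C3 or at the C4 oxygen (giving an ortho-quinone ether) can compete with alkylation at the C2 oxygen, and the quinone may decompose under prolonged basic conditions.

Fallback, from 32 to 33: acid-catalysed exchange with methanol (MeOH, cat. H2SO4, rt) forms the C2–OMe bond by addition of methanol to the protonated quinone and loss of water, under thermodynamic control and without base; no new compound is made.

The four conjugate additions (steps 4, 6, 8 and 10) fix the stereochemical purity of the chain, but they belong to an established reaction class and are not counted among the uncertain steps.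

## Further compounds

F1 | step 18 | methyl 3,5-dioxohexanoate | CC(=O)CC(=O)CC(=O)OC
F2 | step 18 | methyl (16R,18R,20S,22S)-16,18,20,22-tetramethyl-3,5,7-trioxotetracosanoate | CC[C@H](C)C[C@H](C)C[C@H](C)C[C@H](C)CCCCCCCCC(=O)CC(=O)CC(=O)CC(=O)OC
F3 | step 18 | methyl 2,4-dihydroxy-6-[(9R,11R,13S,15S)-9,11,13,15-tetramethylheptadecyl]benzoate | CC[C@H](C)C[C@H](C)C[C@H](C)C[C@H](C)CCCCCCCCc1cc(O)cc(O)c1C(=O)OC
F4 | step 18 | 4-(hydroxymethyl)-5-[(9R,11R,13S,15S)-9,11,13,15-tetramethylheptadecyl]benzene-1,3-diol | CC[C@H](C)C[C@H](C)C[C@H](C)C[C@H](C)CCCCCCCCc1cc(O)cc(O)c1CO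
F5 | step 17 | (10R,12R,14S,16S)-10,12,14,16-tetramethyloctadecanal | CC[C@H](C)C[C@H](C)C[C@H](C)C[C@H](C)CCCCCCCCC=O
F6 | step 17 | methyl (16R,18R,20S,22S)-7-hydroxy-2,16,18,20,22-pentamethyl-3,5-dioxotetracosanoate | CC[C@H](C)C[C@H](C)C[C@H](C)C[C@H](C)CCCCCCCCC(O)CC(=O)CC(=O)C(C)C(=O)OC
F7 | step 19 | 2,4-dihydroxy-5-methyl-6-[(9R,11R,13S,15S)-9,11,13,15-tetramethylheptadecyl]benzaldehyde | CC[C@H](C)C[C@H](C)C[C@H](C)C[C@H](C)CCCCCCCCc1c(C)c(O)cc(O)c1C=O
F8 | step 19 | 5-methyl-6-[(9R,11R,13S,15S)-9,11,13,15-tetramethylheptadecyl]benzene-1,2,4-triol | CC[C@H](C)C[C@H](C)C[C@H](C)C[C@H](C)CCCCCCCCc1c(C)c(O)cc(O)c1O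
F0 | step 20 | none | none
A1 | alternative 1 | 1-tert-butyl 11-methyl (2E,5S,7R,9E)-5,7-dimethylundeca-2,9-dienedioate | COC(=O)/C=C/C[C@H](C)C[C@H](C)C/C=C/C(=O)OC(C)(C)C
A2 | alternative 1 | 1-tert-butyl 11-methyl (3S,5S,7R,9R)-3,5,7,9-tetramethylundecanedioate | COC(=O)C[C@H](C)C[C@H](C)C[C@H](C)C[C@H](C)CC(=O)OC(C)(C)C
A3 | alternative 2 | tert-butyl(dimethyl){[9-(4,4,5,5-tetramethyl-1,3,2-dioxaborolan-2-yl)nonyl]oxy}silane | CC1(C)OB(OC1(C)C)CCCCCCCCCO[Si](C)(C)C(C)(C)C
A4 | alternative 2 | tert-butyl(dimethyl){[(10R,12R,14S,16R)-10,12,14-trimethyl-16-(4,4,5,5-tetramethyl-1,3,2-dioxaborolan-2-yl)heptadecyl]oxy}silane | CC1(C)OB(OC1(C)C)[C@H](C)C[C@H](C)C[C@H](C)C[C@H](C)CCCCCCCCCO[Si](C)(C)C(C)(C)C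
A5 | alternative 2 | (1S)-1-(trimethylstannyl)ethyl 2,4,6-tri(propan-2-yl)benzoate | C[C@H]([Sn](C)(C)C)OC(=O)c1c(cc(cc1C(C)C)C(C)C)C(C)C
A6 | alternative 3 | 4-hydroxy-3-methoxy-4-[(12R,14R,16S,18S)-12,14,16,18-tetramethylicos-2-en-3-yl]cyclobut-2-en-1-one | CC[C@H](C)C[C@H](C)C[C@H](C)C[C@H](C)CCCCCCCCC(=CC)C1(O)C(OC)=CC1=O
A7 | alternative 3 | (12R,14R,16S,18S)-3-iodo-12,14,16,18-tetramethylicos-2-ene | CC[C@H](C)C[C@H](C)C[C@H](C)C[C@H](C)CCCCCCCCC(I)=CC
A8 | alternative 3 | 3-methoxycyclobut-3-ene-1,2-dione | COC1=CC(=O)C1=O
A9 | alternative 3 | 2-methoxy-5-methyl-6-[(9R,11R,13S,15S)-9,11,13,15-tetramethylheptadecyl]benzene-1,4-diol | CC[C@H](C)C[C@H](C)C[C@H](C)C[C@H](C)CCCCCCCCc1c(O)c(OC)cc(O)c1C
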